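**Retrosynthetic overview**
1. 9 ⇒ 6 + 7: cut the bond between the stereocentre and the unsubstituted 2,4-dihydroxyphenyl ring. An enantioselective Brønsted-acid (o-quinone methide) hydroarylation of one arm of the symmetric bis-stilbene 6 with resorcinol sets the only stereocentre in the last step.
2. 6 ⇒ 2 + 2 × 3: both aryl–vinyl bonds come from a double Mizoroki–Heck reaction, with the acetates removed in the same pot.
3. 2 ⇒ 1: acetylation of 4,6-dibromoresorcinol.
4. No ring is formed. All four benzene rings are bought and joined in the order central ring + two 3,5-dihydroxyphenyl rings (step 2), then the 2,4-dihydroxyphenyl ring (step 3).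

Assumption: 1, 3 and both antipodes of the phosphoramide catalyst are taken as purchasable; the (R)-catalyst is taken to give (S)-9, and its antipode is used if a test run shows the opposite sense.

**Step 1**
Reactants: 1 4,6-dibromobenzene-1,3-diol (4,6-dibromoresorcinol)
Product: 2 4,6-dibromo-1,3-phenylene diacetate
Conditions: Ac2O (3 equiv), DMAP (5 mol%), pyridine, 0 °C to rt
Reagents that add atoms: acetic anhydride, CC(=O)OC(C)=O
Why: DMAP-catalysed O-acylation of both phenols, which stops phenoxide formation that would slow oxidative addition and foul the palladium catalyst in the Heck step.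

**Step 2**
Reactants: 2 4,6-dibromo-1,3-phenylene diacetate; 3 5-ethenyl-1,3-phenylene diacetate (3,5-diacetoxystyrene)
Product: 6 4,6-bis[(E)-2-(3,5-dihydroxyphenyl)ethenyl]benzene-1,3-diol, via monostyryl bromide tetraacetate 4 (not isolated), via bis-stilbene hexaacetate 5 (not isolated)
Conditions: 3 (2.5 equiv), Pd(OAc)2 (5 mol%), P(o-tol)3 (12 mol%), Et3N (4 equiv), DMF, 100 °C, dark, Ar; then pyrrolidine (12 equiv), rt, same pot; aq. citric acid work-up
Reagents that add atoms: none
Why: Double Mizoroki–Heck reaction (oxidative addition into each C–Br bond, syn-insertion of the terminal styrene, syn-β-hydride elimination) gives both (E)-stilbene arms, and pyrrolidine then removes all six aryl acetates by aminolysis under non-acidic conditions that the acid-labile 2,4-dihydroxystilbene units tolerate.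

**Step 3**
Reactants: 6 4,6-bis[(E)-2-(3,5-dihydroxyphenyl)ethenyl]benzene-1,3-diol; 7 benzene-1,3-diol (resorcinol)
Product: 9 4-[(1S)-1-(2,4-dihydroxyphenyl)-2-(3,5-dihydroxyphenyl)ethyl]-6-[(E)-2-(3,5-dihydroxyphenyl)ethenyl]benzene-1,3-diol (target), via o-quinone methide 8 (not isolated)
Conditions: 7 (15 equiv), (R)-3,3'-bis(2,4,6-triisopropylphenyl)-BINOL N-triflylphosphoramide (5 mol%), EtOAc/CH2Cl2 1:3, 0.02 M, −10 °C, dark, Ar; Et3N quench at ca. 55% conversion of 6; Sephadex LH-20 then C18 chromatography; recovered 6 recycled
Reagents that add atoms: none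
Why: Proposed new method: the chiral N-triflylphosphoramide protonates the β-carbon (the one next to the 3,5-dihydroxyphenyl ring) of one 2,4-dihydroxystyryl arm of 6 to give o-quinone methide 8 as a hydrogen-bonded contact ion pair; the phosphoramide anion, bound to the o-QM hydroxyl and to one OH of resorcinol, steers C4 of resorcinol onto the Re face of the exocyclic carbon and so sets the (S) centre in an enantioselective Friedel–Crafts hydroarylation; the closest known reaction type is the chiral phosphoric acid-catalysed addition of indoles and naphthols to o-quinone methides generated from o-hydroxybenzyl alcohols or 2-vinylphenols, which has not been shown for β-aryl (stilbene) substrates, for free polyphenols or for resorcinol as the arene.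

**Compound list**
1 | 4,6-dibromobenzene-1,3-diol | Oc1cc(O)c(Br)cc1Br | starting material
2 | 4,6-dibromo-1,3-phenylene diacetate | CC(=O)Oc1cc(OC(C)=O)c(Br)cc1Br | intermediate
3 | 5-ethenyl-1,3-phenylene diacetate (3,5-diacetoxystyrene) | C=Cc1cc(OC(C)=O)cc(OC(C)=O)c1 | starting material
4 | 4-bromo-6-[(E)-2-(3,5-diacetoxyphenyl)ethenyl]-1,3-phenylene diacetate | CC(=O)Oc1cc(OC(C)=O)c(/C=C/c2cc(OC(C)=O)cc(OC(C)=O)c2)cc1Br | intermediate
5 | 4,6-bis[(E)-2-(3,5-diacetoxyphenyl)ethenyl]-1,3-phenylene diacetate | CC(=O)Oc1cc(OC(C)=O)c(/C=C/c2cc(OC(C)=O)cc(OC(C)=O)c2)cc1/C=C/c1cc(OC(C)=O)cc(OC(C)=O)c1 | intermediate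
6 | 4,6-bis[(E)-2-(3,5-dihydroxyphenyl)ethenyl]benzene-1,3-diol | Oc1cc(O)c(/C=C/c2cc(O)cc(O)c2)cc1/C=C/c1cc(O)cc(O)c1 | intermediate
7 | benzene-1,3-diol (resorcinol) | Oc1cccc(O)c1 | starting material
8 | (6E)-6-[2-(3,5-dihydroxyphenyl)ethylidene]-4-[(E)-2-(3,5-dihydroxyphenyl)ethenyl]-3-hydroxycyclohexa-2,4-dien-1-one, held as its O-protonated ion pair with the catalyst | Oc1cc(O)cc(c1)C/C=C1/C(=O)C=C(O)C(/C=C/c2cc(O)cc(O)c2)=C1 | intermediate
9 | 4-[(1S)-1-(2,4-dihydroxyphenyl)-2-(3,5-dihydroxyphenyl)ethyl]-6-[(E)-2-(3,5-dihydroxyphenyl)ethenyl]benzene-1,3-diol | Oc1cc(O)cc(/C=C/c2cc([C@@H](Cc3cc(O)cc(O)c3)c3ccc(O)cc3O)c(O)cc2O)c1 | target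

**Totals and risks**
Total step count: 3. Longest linear sequence: 3 steps (1 → 2 → 6 → 9).

The three steps most likely to fail:

Step 3 (the proposed new reaction). The risks are:
- The enantioselectivity is untested.
- Product 9 still carries one 2,4-dihydroxystilbene arm, so a second addition competes. For two equivalent arms the mono-adduct peaks near 50%, which is why the reaction is stopped at partial conversion and 6 is recycled.
- The outer rings and alkenes of 6 are also nucleophiles. The 15-fold excess of resorcinol and the high dilution are there to outcompete them.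

Fallback, known chemistry: setting out from 6, the same hydroarylation with resorcinol 7 is run with an achiral Brønsted acid (TsOH·H2O 5 mol%, EtOAc, 0 °C, stopped at partial conversion). This is the ordinary acid-catalysed Friedel–Crafts alkylation of a phenol by a hydroxystilbene and gives the racemic triarylethane F1. F1 is resolved by preparative chiral SFC on an amylose carbamate phase (CO2/MeOH), and the (S)-enantiomer rejoins the route at 9.

Step 2 (double Heck and in-pot deacetylation). The risks are that the second Heck on the hindered monostyryl bromide 4 stalls, that the styrene polymerises at 100 °C, and that the acetates scramble.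

Fallback: setting out from 3, cross-metathesis with vinylboronic acid pinacol ester (Hoveyda–Grubbs II 3 mol%, CH2Cl2, 40 °C) gives the (E)-styrylboronic ester F2. A double Suzuki–Miyaura coupling of F2 (2.4 equiv) with 2 (Pd(dppf)Cl2 5 mol%, CsF 6 equiv, dioxane, 80 °C) comes back to the route at 5, which is treated with pyrrolidine as before. Partial loss of acetate in the coupling does no harm, since all acetates are removed next.

Step 1 (the acetate as protecting group). The acetylation itself is safe. The risk is that diacetate 2 is not a workable Heck partner, for example through acetate loss next to the C–Br bonds.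

Fallback: setting out from 1, the protection is dropped and the free dibromoresorcinol is coupled directly with 3 (2.5 equiv) under conditions for electron-rich aryl bromides (Pd2(dba)3 2.5 mol%, [HP(t-Bu)3]BF4 10 mol%, Cy2NMe 4 equiv, dioxane, 90 °C). This gives the bis-stilbene tetraacetate F3, which is treated with pyrrolidine in the same pot and comes back to the route at 6.

**Further compounds**
F1 | step 3 | racemic 4-[1-(2,4-dihydroxyphenyl)-2-(3,5-dihydroxyphenyl)ethyl]-6-[(E)-2-(3,5-dihydroxyphenyl)ethenyl]benzene-1,3-diol | Oc1cc(O)cc(/C=C/c2cc(C(Cc3cc(O)cc(O)c3)c3ccc(O)cc3O)c(O)cc2O)c1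
F2 | step 2 | 5-[(E)-2-(4,4,5,5-tetramethyl-1,3,2-dioxaborolan-2-yl)ethenyl]-1,3-phenylene diacetate | CC(=O)Oc1cc(OC(C)=O)cc(/C=C/B2OC(C)(C)C(C)(C)O2)c1
F3 | step 1 | 4,6-bis[(E)-2-(3,5-diacetoxyphenyl)ethenyl]benzene-1,3-diol | Oc1cc(O)c(/C=C/c2cc(OC(C)=O)cc(OC(C)=O)c2)cc1/C=C/c1cc(OC(C)=O)cc(OC(C)=O)c1
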